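**Retrosynthetic overview**

1. The target has ring A (trimethoxybenzene), ring B (2,6-dimethoxycyclohexa-2,5-dienone, spiro at C-1′) and the seven-membered ring C, which carries the trans methyls at C-7/C-8 and the C-9 benzoate.
2. Ring C is cut at C(spiro)–CH2 and at C(aryl)–CH(OBz). This is a formal (4+3) spiroannulation of a 2′-bromobiaryl silyl ether (1,3-dinucleophile) with (2S,3S)-4-bromo-2,3-dimethylbutanal (1,4-dielectrophile) and benzoyl chloride, run in one flask as the last step.
3. Enabling feature: the spiro carbon C-1′ lies para to the carbonyl of ring B, so ring B is a 2,6-dimethoxyphenol dearomatised at its para carbon, and the ring-A carbon C-9a that bears CH(OBz) is ortho to the biaryl bond. The three-atom unit C-1′–C-4a–C-9a can therefore act twice as a carbon nucleophile (aryllithium, then phenoxide para carbon); ring B is symmetrical, so C-1′ is not stereogenic.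
4. The biaryl comes from a site-selective Suzuki coupling at the iodide of 1-bromo-2-iodo-3,4,5-trimethoxybenzene. The chain comes from C2-symmetric (2S,3S)-2,3-dimethylbutane-1,4-diol (oxidative homocoupling of two molecules of a propionyl oxazolidinone), whose two ends are equivalent.
5. Ring order: rings A and B are bought as arenes and joined first; ring C is closed last, in the operation that dearomatises ring B.

Key step: step 9

Assumption: the enolate homocoupling of step 4 is taken to follow the facial bias of the corresponding Evans alkylation at both new centres, so that the (R)-auxiliary gives the (2S,3S) unit; with the opposite sense the (S)-auxiliary would be used.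

**Route**

Step 1
Reactants: 1 5-bromo-1,2,3-trimethoxybenzene
Product: 2 1-bromo-2-iodo-3,4,5-trimethoxybenzene
Conditions: NIS (1.05 equiv), CF3CO2H (cat.), MeCN, rt
Reagents that add atoms: N-iodosuccinimide, O=C1CCC(=O)N1I
Why: Electrophilic aromatic iodination; the two free ring positions are equivalent and each is ortho and para to a methoxy group, so a single mono-iodide should form.

Step 2
Reactants: 2 1-bromo-2-iodo-3,4,5-trimethoxybenzene; 3 2,6-dimethoxy-4-(4,4,5,5-tetramethyl-1,3,2-dioxaborolan-2-yl)phenol
Product: 4 4-(6-bromo-2,3,4-trimethoxyphenyl)-2,6-dimethoxyphenol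
Conditions: Pd(PPh3)4 (5 mol %), K2CO3, 1,4-dioxane/H2O, 80 °C
Reagents that add atoms: none
Why: Suzuki–Miyaura coupling; oxidative addition of zerovalent palladium into the C–I bond is much faster than into the C–Br bond, so the bromine ortho to the new biaryl bond should be kept.

Step 3
Reactants: 4 4-(6-bromo-2,3,4-trimethoxyphenyl)-2,6-dimethoxyphenol
Product: 5 [4-(6-bromo-2,3,4-trimethoxyphenyl)-2,6-dimethoxyphenoxy](tert-butyl)dimethylsilane
Conditions: TBSCl, imidazole, DMF, rt
Reagents that add atoms: tert-butyldimethylsilyl chloride, CC(C)(C)[Si](C)(C)Cl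
Why: Silyl ether formation; it masks the O–H toward tert-butyllithium and stores the phenoxide for later release by fluoride.

Step 4
Reactants: 6 (4R)-4-benzyl-3-propanoyl-1,3-oxazolidin-2-one (two molecules are joined; the second is entered under the reagents that add atoms)
Product: 8 (2S,3S)-1,4-bis[(4R)-4-benzyl-2-oxo-1,3-oxazolidin-3-yl]-2,3-dimethylbutane-1,4-dione, via lithium Z-enolate 7 (not isolated)
Conditions: LiN(i-Pr)2 (1.1 equiv per imide), THF, −78 °C; then TiCl4 (1.1 equiv per imide), −78 °C to rt
Reagents that add atoms: second molecule of 6, (4R)-4-benzyl-3-propanoyl-1,3-oxazolidin-2-one, CCC(=O)N1[C@H](Cc2ccccc2)COC1=O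
Why: Oxidative homocoupling of a chiral imide enolate, in which two molecules of 6 are joined at their α-carbons while tetravalent titanium is reduced to trivalent titanium; the benzyl group shields one face of each Z-enolate as in an Evans alkylation, so both new centres should be S and the C2-symmetric dimer should predominate.

Step 5
Reactants: 8 (2S,3S)-1,4-bis[(4R)-4-benzyl-2-oxo-1,3-oxazolidin-3-yl]-2,3-dimethylbutane-1,4-dione
Product: 9 (2S,3S)-2,3-dimethylbutane-1,4-diol
Conditions: LiBH4, MeOH (2 equiv), THF, 0 °C to rt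
Reagents that add atoms: none
Why: Reductive cleavage of N-acyloxazolidinones with LiBH4; both imide carbonyls should go to CH2OH without touching the α-centres, and the auxiliary is recovered.

Step 6
Reactants: 9 (2S,3S)-2,3-dimethylbutane-1,4-diol
Product: 11 (3S,4S)-3,4-dimethyloxolan-2-one, via lactol 10 (not isolated)
Conditions: TEMPO (10 mol %), PhI(OAc)2 (2.2 equiv), CH2Cl2, rt
Reagents that add atoms: none
Why: Oxoammonium-mediated oxidative lactonisation of a 1,4-diol; the two hydroxymethyl ends are equivalent by C2 symmetry, so a single trans lactone should form under non-epimerising conditions.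

Step 7
Reactants: 11 (3S,4S)-3,4-dimethyloxolan-2-one
Product: 12 ethyl (2S,3S)-4-bromo-2,3-dimethylbutanoate
Conditions: HBr (gas), EtOH, 0 °C to rt
Reagents that add atoms: hydrogen bromide, Br; ethanol, CCO
Why: Acid-mediated ring opening of a γ-lactone with hydrogen bromide in ethanol (bromide ends up on the former O–CH2 carbon and the carboxyl group is esterified); no stereocentre takes part.

Step 8
Reactants: 12 ethyl (2S,3S)-4-bromo-2,3-dimethylbutanoate
Product: 13 (2S,3S)-4-bromo-2,3-dimethylbutanal
Conditions: i-Bu2AlH (1.05 equiv), CH2Cl2, −78 °C; aq. KNaC4H4O6 work-up; used crude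
Reagents that add atoms: none
Why: Partial reduction of an ester with diisobutylaluminium hydride at low temperature should stop at the aldehyde, and the α-centre should survive cold, non-basic handling.

Step 9
Reactants: 5 [4-(6-bromo-2,3,4-trimethoxyphenyl)-2,6-dimethoxyphenoxy](tert-butyl)dimethylsilane; 13 (2S,3S)-4-bromo-2,3-dimethylbutanal
Product: 18 (7R,8S,9R)-2,3,3',4,5'-pentamethoxy-7,8-dimethyl-4'-oxo-6,7,8,9-tetrahydrospiro[benzo[7]annulene-5,1'-cyclohexane]-2',5'-dien-9-yl benzoate, via aryllithium 14 (not isolated), via lithium alkoxide 15 (not isolated), via bromo benzoate 16 (not isolated), via cesium phenoxide 17 (not isolated)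
Conditions: t-BuLi (2.0 equiv), THF, −78 °C; then 13, −78 °C; then PhCOCl (1.0 equiv), −78 to 0 °C; then dilution with DMF (to 0.01 M), CsF (3 equiv), 80 °C
Reagents that add atoms: benzoyl chloride, O=C(Cl)c1ccccc1
Why: Proposed new method: bromine–lithium exchange gives aryllithium 14, which adds to the aldehyde of 13 to give alkoxide 15; benzoyl chloride acylates the alkoxide to 16 before it can displace the primary bromide, and fluoride then cleaves the aryl silyl ether so that phenoxide 17 attacks CH2Br through its para carbon and ring B becomes the dienone. The closest known reaction types are aryllithium addition to an α-branched aldehyde with acyl capture of the alkoxide, and the base- or fluoride-triggered intramolecular para-C-alkylation of a phenoxide by a tethered alkyl halide, which is known for five- and six-membered spiro rings but has not been shown for a seven-membered ring closed across a biaryl bond. Ring C closes by a 7-exo-tet SN2 displacement in which the two sp2 carbons of ring A and the twisted biaryl bond hold the bromide over the face of the nucleophilic carbon. C-9 is the only new stereocentre and should be set by Felkin–Anh addition anti to the sec-alkyl group at the α-carbon of 13, which leads to the (9R) configuration; C-7 and C-8 are carried over from 13 and the spiro carbon is not stereogenic. The step needs carbon over oxygen alkylation and ring closure over intermolecular reaction: the phenoxide oxygen lies para to the tether and between two methoxy groups, so only C-1′ can reach the bromide within the molecule, and high dilution disfavours the intermolecular path.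

**Compound list**

1 | 5-bromo-1,2,3-trimethoxybenzene | COc1cc(Br)cc(OC)c1OC | starting material
2 | 1-bromo-2-iodo-3,4,5-trimethoxybenzene | COc1cc(Br)c(I)c(OC)c1OC | intermediate
3 | 2,6-dimethoxy-4-(4,4,5,5-tetramethyl-1,3,2-dioxaborolan-2-yl)phenol | COc1cc(B2OC(C)(C)C(C)(C)O2)cc(OC)c1O | starting material
4 | 4-(6-bromo-2,3,4-trimethoxyphenyl)-2,6-dimethoxyphenol | COc1cc(-c2c(Br)cc(OC)c(OC)c2OC)cc(OC)c1O | intermediate
5 | [4-(6-bromo-2,3,4-trimethoxyphenyl)-2,6-dimethoxyphenoxy](tert-butyl)dimethylsilane | COc1cc(-c2c(Br)cc(OC)c(OC)c2OC)cc(OC)c1O[Si](C)(C)C(C)(C)C | intermediate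
6 | (4R)-4-benzyl-3-propanoyl-1,3-oxazolidin-2-one | CCC(=O)N1[C@H](Cc2ccccc2)COC1=O | starting material
7 | lithium Z-enolate of 6 | C/C=C(\O[Li])N1[C@H](Cc2ccccc2)COC1=O | intermediate
8 | (2S,3S)-1,4-bis[(4R)-4-benzyl-2-oxo-1,3-oxazolidin-3-yl]-2,3-dimethylbutane-1,4-dione | O=C([C@@H](C)[C@H](C)C(=O)N1[C@H](Cc2ccccc2)COC1=O)N1[C@H](Cc2ccccc2)COC1=O | intermediate
9 | (2S,3S)-2,3-dimethylbutane-1,4-diol | OC[C@@H](C)[C@H](C)CO | intermediate
10 | (3S,4S)-3,4-dimethyloxolan-2-ol (lactol, both anomers) | OC1OC[C@@H](C)[C@@H]1C | intermediate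
11 | (3S,4S)-3,4-dimethyloxolan-2-one | O=C1OC[C@@H](C)[C@@H]1C | intermediate
12 | ethyl (2S,3S)-4-bromo-2,3-dimethylbutanoate | BrC[C@@H](C)[C@H](C)C(=O)OCC | intermediate
13 | (2S,3S)-4-bromo-2,3-dimethylbutanal | BrC[C@@H](C)[C@H](C)C=O | intermediate
14 | {2-[4-(tert-butyldimethylsilyloxy)-3,5-dimethoxyphenyl]-3,4,5-trimethoxyphenyl}lithium | COc1cc(-c2c([Li])cc(OC)c(OC)c2OC)cc(OC)c1O[Si](C)(C)C(C)(C)C | intermediate
15 | lithium (1R,2S,3S)-4-bromo-1-{2-[4-(tert-butyldimethylsilyloxy)-3,5-dimethoxyphenyl]-3,4,5-trimethoxyphenyl}-2,3-dimethylbutan-1-olate | BrC[C@@H](C)[C@H](C)[C@@H](O[Li])c1cc(OC)c(OC)c(OC)c1-c1cc(OC)c(O[Si](C)(C)C(C)(C)C)c(OC)c1 | intermediate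
16 | (1R,2S,3S)-4-bromo-1-{2-[4-(tert-butyldimethylsilyloxy)-3,5-dimethoxyphenyl]-3,4,5-trimethoxyphenyl}-2,3-dimethylbutyl benzoate | BrC[C@@H](C)[C@H](C)[C@@H](OC(=O)c1ccccc1)c1cc(OC)c(OC)c(OC)c1-c1cc(OC)c(O[Si](C)(C)C(C)(C)C)c(OC)c1 | intermediate
17 | cesium 4-{6-[(1R,2S,3S)-1-(benzoyloxy)-4-bromo-2,3-dimethylbutyl]-2,3,4-trimethoxyphenyl}-2,6-dimethoxyphenolate | BrC[C@@H](C)[C@H](C)[C@@H](OC(=O)c1ccccc1)c1cc(OC)c(OC)c(OC)c1-c1cc(OC)c([O-])c(OC)c1.[Cs+] | intermediate
18 | (7R,8S,9R)-2,3,3',4,5'-pentamethoxy-7,8-dimethyl-4'-oxo-6,7,8,9-tetrahydrospiro[benzo[7]annulene-5,1'-cyclohexane]-2',5'-dien-9-yl benzoate | COC1=CC2(C=C(OC)C1=O)C[C@@H](C)[C@H](C)[C@@H](OC(=O)c1ccccc1)c1cc(OC)c(OC)c(OC)c12 | target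

**Step count and risks**

Total steps: 9. Longest linear sequence: 6 steps (steps 4 to 9).

Steps most likely to fail:

Step 9. The seven-membered C-alkylation may be too slow, so that intermolecular O-alkylation, elimination of hydrogen bromide or displacement of bromide by fluoride takes over. The aryllithium may also enolise the aldehyde or add with insufficient facial selectivity, and the benzylic ester may ionise on heating. The fallback closes ring C through the aryl–spiro bond by phenolic oxidative coupling; it sets out from 13 and comes back to the route at 18. Addition of commercial 3,4,5-trimethoxyphenylmagnesium bromide to 13 (THF, −78 °C, cold quench) should give (1R,2S,3S)-4-bromo-2,3-dimethyl-1-(3,4,5-trimethoxyphenyl)butan-1-ol F1, from which the minor C-1 epimer can be removed in this open-chain series. Benzoylation (PhCOCl, pyridine, DMAP) should give (1R,2S,3S)-4-bromo-2,3-dimethyl-1-(3,4,5-trimethoxyphenyl)butyl benzoate F2. Nickel-catalysed reductive cross-electrophile coupling of the primary bromide with commercial 4-bromo-2,6-dimethoxyphenol (NiI2, 4,4'-di-tert-butyl-2,2'-bipyridine, Zn, DMA, 60 °C) should give (1R,2S,3R)-4-(4-hydroxy-3,5-dimethoxyphenyl)-2,3-dimethyl-1-(3,4,5-trimethoxyphenyl)butyl benzoate F3. Oxidation of the phenol with PhI(OCOCF3)2 in CF3CH2OH at −40 °C should then let the trimethoxyphenyl ring attack the para carbon of the oxidised phenol through its position ortho to the side chain and para to a methoxy group, which gives 18.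

Step 4. Diastereocontrol may be lost in the enolate dimerisation (unlike coupling to the meso-type dimer), and conversion may be low through enolate decomposition. The fallback builds the two centres one after the other; it sets out from 6 and comes back to the route at 11. Evans alkylation of the sodium enolate of 6 with tert-butyl bromoacetate (NaN(SiMe3)2, THF, −78 °C) should give tert-butyl (3S)-4-[(4R)-4-benzyl-2-oxo-1,3-oxazolidin-3-yl]-3-methyl-4-oxobutanoate F4. LiBH4 should cleave the imide selectively to tert-butyl (3S)-4-hydroxy-3-methylbutanoate F5, and CF3CO2H should remove the tert-butyl group and close (4S)-4-methyloxolan-2-one F6. Methylation of its lithium enolate (LiN(i-Pr)2, MeI, −78 °C) should occur trans to the ring methyl and give 11.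

Step 7. Ring opening may stay incomplete because the disubstituted lactone re-closes on concentration, and acid may promote epimerisation next to the carbonyl. The fallback avoids the lactone and the ester; it sets out from 9 and comes back to the route at 13. Mono-silylation of the diol (NaH, TBSCl, THF) should give (2S,3S)-4-[tert-butyl(dimethyl)silyl]oxy-2,3-dimethylbutan-1-ol F7. Bromination (CBr4, PPh3) should give [(2S,3S)-4-bromo-2,3-dimethylbutoxy](tert-butyl)dimethylsilane F8, and HF·pyridine should release (2S,3S)-4-bromo-2,3-dimethylbutan-1-ol F9. Oxidation with Dess–Martin periodinane should give 13.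

**Further compounds**

F1 | step 9 | (1R,2S,3S)-4-bromo-2,3-dimethyl-1-(3,4,5-trimethoxyphenyl)butan-1-ol | BrC[C@@H](C)[C@H](C)[C@@H](O)c1cc(OC)c(OC)c(OC)c1
F2 | step 9 | (1R,2S,3S)-4-bromo-2,3-dimethyl-1-(3,4,5-trimethoxyphenyl)butyl benzoate | BrC[C@@H](C)[C@H](C)[C@@H](OC(=O)c1ccccc1)c1cc(OC)c(OC)c(OC)c1
F3 | step 9 | (1R,2S,3R)-4-(4-hydroxy-3,5-dimethoxyphenyl)-2,3-dimethyl-1-(3,4,5-trimethoxyphenyl)butyl benzoate | COc1cc(C[C@@H](C)[C@H](C)[C@@H](OC(=O)c2ccccc2)c2cc(OC)c(OC)c(OC)c2)cc(OC)c1O
F4 | step 4 | tert-butyl (3S)-4-[(4R)-4-benzyl-2-oxo-1,3-oxazolidin-3-yl]-3-methyl-4-oxobutanoate | O=C(N1[C@H](Cc2ccccc2)COC1=O)[C@@H](C)CC(=O)OC(C)(C)C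
F5 | step 4 | tert-butyl (3S)-4-hydroxy-3-methylbutanoate | OC[C@@H](C)CC(=O)OC(C)(C)C
F6 | step 4 | (4S)-4-methyloxolan-2-one | O1C[C@@H](C)CC1=O
F7 | step 7 | (2S,3S)-4-[tert-butyl(dimethyl)silyl]oxy-2,3-dimethylbutan-1-ol | OC[C@@H](C)[C@H](C)CO[Si](C)(C)C(C)(C)C
F8 | step 7 | [(2S,3S)-4-bromo-2,3-dimethylbutoxy](tert-butyl)dimethylsilane | BrC[C@@H](C)[C@H](C)CO[Si](C)(C)C(C)(C)C
F9 | step 7 | (2S,3S)-4-bromo-2,3-dimethylbutan-1-ol | BrC[C@@H](C)[C@H](C)CO
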